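Two questions were asked of this flask: when target stands highest, and how high.

| flask | starting material | partner | remark | time |
|---|---|---|---|---|
| dawn | 1.1 M | 1.5 equiv | run made earlier |  |
| noon | 1.8 M | 1.5 equiv | run made earlier |  |
| autumn | 0.80 M | 2.2 equiv | run made earlier |  |
| flask | 0.80 M | 1.50 equiv |  | 25 min |

| run | time / min | target / % | starting material / % |
|---|---|---|---|
| dawn | 0.500 | 31.9 | 0.1 |
| dawn | 1.33 | 43.1 | 0.1 |
| dawn | 3.00 | 40.9 | 0 |
| dawn | 6.00 | 36.9 | 0.3 |
| dawn | 15.0 | 36.8 | 0.4 |
| noon | 0.500 | 41.0 | 0.4 |
| noon | 1.33 | 48.2 | 0 |
| noon | 3.00 | 42.2 | 0 |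
| noon | 6.00 | 38.6 | 0 |
| noon | 15.0 | 37.6 | 0 |
| autumn | 0.500 | 35.9 | 0.2 |
| autumn | 1.33 | 49.5 | 0.2 |
| autumn | 3.00 | 45.8 | 0 |
| autumn | 6.00 | 42.3 | 0 |
| autumn | 15.0 | 40.9 | 0 |

(readings scatter by 0.3 percentage points)

1. time up to 25 min at which target stands highest
2. the amount of target, in percent of the starting material charged, at that time

- a species is counted by the starting material in it: one homo product counts as two
- candidate steps: starting material -> intermediate; partner + intermediate -> target; 2 intermediate -> homo product; target <-> isomer of the product

Starting material was down to 0.1% at the first dawn reading, so the later rise and fall of target belonged to later steps. Dawn and noon, both at 1.5 equiv, ended close together, at 36.8% and 37.6%. So I took the dawn plateau for the flask, which has the same equivalents. But their highest readings differed, and so did their charged partner concentrations, 1.65 M and 2.70 M. Among the candidate steps, partner enters the capture of intermediate but not the exchange of target and isomer of the product. So I compared the overshoot, highest target reading over last reading, a measure of kinetic against thermodynamic control. It read 1.17 at dawn and 1.28 at noon. The overshoot gain, its rise per molar of partner at fixed equivalents, was 0.105 L mol⁻¹.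

The flask was charged with 1.20 M of partner, less than dawn. The gain therefore gave an overshoot of 1.12 and a peak of 41.4%, which I placed between 1.33 min and 3.00 min.

The forecast said 41.5% at 2 min, expecting “a later, lower peak”.

The flask gave 40.3% at 2.03 min, with 30.3% as homo product by then. Target in the flask ended at 36.7%, so its overshoot was 1.10, against my 1.12.

    starting material → intermediate (k = 0.248 s⁻¹)
    partner + intermediate → target (k = 0.0142 L mol⁻¹ s⁻¹)
    2 intermediate → homo product (k = 0.00973 L mol⁻¹ s⁻¹)
    target ⇌ isomer of the product (K = 0.870, k = 0.00627 s⁻¹)

The neighbour flask with 1.4 M of starting material starts with 2.10 M of partner, so the gain gives an overshoot of 1.22 and a peak of 44.9%. Computed, that neighbour flask peaks at 45.8% and ends at 37.2%.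

The numbers in the tables were computed for an exercise; the scatter is artificial.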